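**Plan**
- Numbering: 1,2-dihydronaphthalene. Ring A is the benzene ring C4a–C8a (oxygens on C6 and C7), ring B is C1–C4/C4a/C8a with C3=C4, ring C is the 2-pyranone on C1. The target is (1R,2S), 1,2-trans.
- Retrosynthetic cuts, in order: the five O-alkyl groups; C4–C4a (ring B opens to an aryl bromide and a 2-methylenesuccinate); C4a–Br; C1–C2; the C1–aryl bond; ring C back to diethyl oxalate and ethyl 3-methylbut-2-enoate.
- Enabling feature: C4 is an unsubstituted vinylic CH bonded to ring A at C4a and β to the C3 ester. This is the pattern left when an arylpalladium at C4a adds to the CH2 end of an acrylate and then loses hydride.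
- Forward order: ring C first; ring A joined to the future C1 by Suzuki coupling; the C2–C3 diester unit added at C1; bromine put on C4a only then, so that no earlier step has to tolerate an aryl bromide; ring B closed last; deprotection.
- Stereochemistry: C1 and C2 are set together in the cinchona-catalysed allylic alkylation of step 6. The Heck closure creates no stereocentre and no later step touches C1 or C2.

Key step: step 8

Assumption: the sense of induction and the preferred diastereomer in step 6 have to be established by experiment. The pseudoenantiomeric (DHQD)2PHAL and (DHQ)2PHAL are the candidates; another dimeric cinchona ether would be used if needed.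

**Step 1**
Reactants: 1 ethyl 3-methylbut-2-enoate; 2 diethyl oxalate
Product: 4 ethyl 4-methyl-2-oxo-2H-pyran-6-carboxylate, via potassium enolate of diethyl 4-methyl-2-oxohex-4-enedioate 3 (not isolated)
Conditions: KOEt, Et2O–EtOH, 0 °C → rt; then conc. HCl (aq), 0 °C → rt
Reagents that add atoms: none
Why: Vinylogous Claisen condensation of the γ-deprotonated enoate with the oxalate, followed by acid-induced lactonisation of the enol oxygen onto the conjugated ester, is the classical entry to 4-methyl-2-pyranone-6-carboxylates.

**Step 2**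
Reactants: 4 ethyl 4-methyl-2-oxo-2H-pyran-6-carboxylate
Product: 5 ethyl 4-(bromomethyl)-2-oxo-2H-pyran-6-carboxylate
Conditions: NBS (1.05 equiv), AIBN (azobisisobutyronitrile, cat.), PhCF3, 80 °C
Reagents that add atoms: N-bromosuccinimide, O=C1CCC(=O)N1Br
Why: Wohl–Ziegler bromination should be selective because the 4-methyl group is the only allylic C–H position and the ester-deactivated ring resists ionic bromination.

**Step 3**
Reactants: 5 ethyl 4-(bromomethyl)-2-oxo-2H-pyran-6-carboxylate; 6 (3,4-dimethoxyphenyl)boronic acid
Product: 7 ethyl 4-[(3,4-dimethoxyphenyl)methyl]-2-oxo-2H-pyran-6-carboxylate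
Conditions: Pd(OAc)2 (3 mol %), PPh3 (6 mol %), K3PO4·H2O, toluene, 80 °C
Reagents that add atoms: none
Why: Suzuki–Miyaura sp3–sp2 coupling should work because the activated allylic C–Br bond adds readily to zerovalent palladium, the resulting alkylpalladium has no β-hydrogen, and the heterogeneous phosphate base spares the pyranone.

**Step 4**
Reactants: 8 methyl acrylate; 9 methyl glyoxylate
Product: 10 dimethyl 2-hydroxy-3-methylidenebutanedioate (racemic)
Conditions: DABCO (1,4-diazabicyclo[2.2.2]octane, 20 mol %), 1,4-dioxane, rt
Reagents that add atoms: none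
Why: Morita–Baylis–Hillman reaction of an acrylate with the highly electrophilic glyoxylate aldehyde; the racemic carbinol is acceptable because this carbon becomes planar in the ammonium intermediate of step 6.

**Step 5**
Reactants: 10 dimethyl 2-hydroxy-3-methylidenebutanedioate
Product: 11 dimethyl 2-[(tert-butoxycarbonyl)oxy]-3-methylidenebutanedioate (racemic)
Conditions: Boc2O, DMAP (4-(dimethylamino)pyridine, 10 mol %), CH2Cl2, 0 °C → rt
Reagents that add atoms: di-tert-butyl dicarbonate, CC(C)(C)OC(=O)OC(=O)OC(C)(C)C
Why: DMAP-catalysed O-acylation with Boc2O is the standard preparation of Morita–Baylis–Hillman carbonates.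

**Step 6**
Reactants: 7 ethyl 4-[(3,4-dimethoxyphenyl)methyl]-2-oxo-2H-pyran-6-carboxylate; 11 dimethyl 2-[(tert-butoxycarbonyl)oxy]-3-methylidenebutanedioate
Product: 12 dimethyl (2S)-2-[(S)-(3,4-dimethoxyphenyl)[6-(ethoxycarbonyl)-2-oxo-2H-pyran-4-yl]methyl]-3-methylidenebutanedioate
Conditions: (DHQD)2PHAL or (DHQ)2PHAL (hydroquinidine or hydroquinine 1,4-phthalazinediyl diether, 10 mol %, whichever gives 12), toluene, 25–40 °C
Reagents that add atoms: none
Why: Proposed new method: the quinuclidine nitrogen displaces the carbonate by SN2′ attack to give a chiral 2-(ammoniomethyl)butenedioate plus CO2 and tert-butoxide; the tert-butoxide deprotonates the methylene of 7, which is activated by both the aryl group and the vinylogous lactone; the extended enolate then attacks the CH(CO2Me) carbon through its exocyclic benzylic carbon in a second SN2′ step that releases the catalyst and sets C1 and C2 within the chiral ion pair; the closest known reaction type is the cinchona-catalysed asymmetric allylic alkylation of Morita–Baylis–Hillman carbonates with butenolides and related vinylogous lactone pronucleophiles; the major diastereomer would be isolated by chromatography and its configuration confirmed after ring closure.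

**Step 7**
Reactants: 12 dimethyl (2S)-2-[(S)-(3,4-dimethoxyphenyl)[6-(ethoxycarbonyl)-2-oxo-2H-pyran-4-yl]methyl]-3-methylidenebutanedioate
Product: 13 dimethyl (2S)-2-[(R)-(2-bromo-4,5-dimethoxyphenyl)[6-(ethoxycarbonyl)-2-oxo-2H-pyran-4-yl]methyl]-3-methylidenebutanedioate
Conditions: NBS (1.05 equiv), MeCN, 0 °C → rt, dark
Reagents that add atoms: N-bromosuccinimide, O=C1CCC(=O)N1Br
Why: Electrophilic aromatic bromination should go to the ring position para to a methoxy group and ortho to the benzylic carbon (the future C4a), as in brominations of 4-alkylveratroles, while the electron-poor acrylate and pyranone stay inert; the descriptor at the methine changes from S to R only because bromine raises the aryl group above the pyranone in priority.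

**Step 8**
Reactants: 13 dimethyl (2S)-2-[(R)-(2-bromo-4,5-dimethoxyphenyl)[6-(ethoxycarbonyl)-2-oxo-2H-pyran-4-yl]methyl]-3-methylidenebutanedioate
Product: 14 dimethyl (1R,2S)-1-[6-(ethoxycarbonyl)-2-oxo-2H-pyran-4-yl]-6,7-dimethoxy-1,2-dihydronaphthalene-2,3-dicarboxylate
Conditions: Pd(OAc)2 (10 mol %), PPh3 (20 mol %), n-Bu4NBr, NaHCO3, DMF, 90 °C, argon
Reagents that add atoms: none
Why: Zerovalent palladium formed from Pd(OAc)2 and PPh3 inserts into the C4a–Br bond, the arylpalladium adds syn across the 1,1-disubstituted acrylate with the aryl group going to the CH2 terminus (C4) and palladium to C3, and syn β-hydride elimination of a C4 hydrogen releases the C3=C4 alkene while NaHCO3 takes up HBr. The closest known reaction type is the 6-endo intramolecular Mizoroki–Heck cyclisation of 2-bromoaryl-tethered α-substituted acrylates to 1,2-dihydronaphthalene-3-carboxylates. Ring B closes in the 6-endo-trig mode through the new C4–C4a bond. No stereocentre is created, and C1 and C2 should be carried through unchanged because only a hydrogen carbonate base is present. The step needs 6-endo insertion to beat 5-exo and hydride loss toward C4 instead of C2: the acrylate polarity directs the aryl group to the β-carbon, the fully substituted ester-bearing α-carbon hinders 5-exo attack, and elimination toward benzylic C4 gives the alkene conjugated with both ring A and the C3 ester.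

**Step 9**
Reactants: 14 dimethyl (1R,2S)-1-[6-(ethoxycarbonyl)-2-oxo-2H-pyran-4-yl]-6,7-dimethoxy-1,2-dihydronaphthalene-2,3-dicarboxylate
Product: 15 dimethyl (1R,2S)-1-[6-(ethoxycarbonyl)-2-oxo-2H-pyran-4-yl]-6,7-dihydroxy-1,2-dihydronaphthalene-2,3-dicarboxylate
Conditions: BBr3 (6 equiv), CH2Cl2, −78 → 0 °C; then ice-water
Reagents that add atoms: none
Why: Lewis-acid ether cleavage, in which BBr3 complexes the two adjacent methoxy oxygens and bromide removes the methyl groups by SN2, should spare the alkyl esters and the lactone at or below 0 °C.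

**Step 10**
Reactants: 15 dimethyl (1R,2S)-1-[6-(ethoxycarbonyl)-2-oxo-2H-pyran-4-yl]-6,7-dihydroxy-1,2-dihydronaphthalene-2,3-dicarboxylate
Product: 16 (1R,2S)-1-(6-carboxy-2-oxo-2H-pyran-4-yl)-6,7-dihydroxy-1,2-dihydronaphthalene-2,3-dicarboxylic acid (CNP0195322.1)
Conditions: 6 M HCl (aq)–1,4-dioxane (1:1), 80 °C, argon; reversed-phase purification
Reagents that add atoms: water, O
Why: Acid-catalysed ester hydrolysis is chosen because the 2-pyranone opens in alkali but is retained in acid (2-pyranone-6-carboxylic acids are classically freed from their esters this way), C1 cannot enolise under these conditions, and the 1,2-trans arrangement at C2 is expected to be the preferred one.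

**Compound list**
1 | ethyl 3-methylbut-2-enoate | CCOC(=O)C=C(C)C | starting material
2 | diethyl oxalate | CCOC(=O)C(=O)OCC | starting material
3 | potassium enolate of diethyl (4Z)-4-methyl-2-oxohex-4-enedioate (potassium (2Z,4Z)-1,6-diethoxy-4-methyl-1,6-dioxohexa-2,4-dien-2-olate) | CCOC(=O)/C([O-])=C/C(C)=C\C(=O)OCC.[K+] | intermediate (not isolated)
4 | ethyl 4-methyl-2-oxo-2H-pyran-6-carboxylate | CCOC(=O)c1cc(C)cc(=O)o1 | intermediate
5 | ethyl 4-(bromomethyl)-2-oxo-2H-pyran-6-carboxylate | CCOC(=O)c1cc(CBr)cc(=O)o1 | intermediate
6 | (3,4-dimethoxyphenyl)boronic acid | COc1ccc(B(O)O)cc1OC | starting material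
7 | ethyl 4-[(3,4-dimethoxyphenyl)methyl]-2-oxo-2H-pyran-6-carboxylate | CCOC(=O)c1cc(Cc2ccc(OC)c(OC)c2)cc(=O)o1 | intermediate
8 | methyl acrylate | C=CC(=O)OC | starting material
9 | methyl glyoxylate | COC(=O)C=O | starting material
10 | dimethyl 2-hydroxy-3-methylidenebutanedioate (racemic) | C=C(C(=O)OC)C(O)C(=O)OC | intermediate
11 | dimethyl 2-[(tert-butoxycarbonyl)oxy]-3-methylidenebutanedioate (racemic) | C=C(C(=O)OC)C(OC(=O)OC(C)(C)C)C(=O)OC | intermediate
12 | dimethyl (2S)-2-[(S)-(3,4-dimethoxyphenyl)[6-(ethoxycarbonyl)-2-oxo-2H-pyran-4-yl]methyl]-3-methylidenebutanedioate | COc1ccc([C@@H](c2cc(C(=O)OCC)oc(=O)c2)[C@@H](C(=C)C(=O)OC)C(=O)OC)cc1OC | intermediate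
13 | dimethyl (2S)-2-[(R)-(2-bromo-4,5-dimethoxyphenyl)[6-(ethoxycarbonyl)-2-oxo-2H-pyran-4-yl]methyl]-3-methylidenebutanedioate | Brc1cc(OC)c(OC)cc1[C@@H](c1cc(C(=O)OCC)oc(=O)c1)[C@@H](C(=C)C(=O)OC)C(=O)OC | intermediate (Heck precursor)
14 | dimethyl (1R,2S)-1-[6-(ethoxycarbonyl)-2-oxo-2H-pyran-4-yl]-6,7-dimethoxy-1,2-dihydronaphthalene-2,3-dicarboxylate | COC(=O)C1=Cc2cc(OC)c(OC)cc2[C@@H](c2cc(C(=O)OCC)oc(=O)c2)[C@@H]1C(=O)OC | intermediate (Heck product)
15 | dimethyl (1R,2S)-1-[6-(ethoxycarbonyl)-2-oxo-2H-pyran-4-yl]-6,7-dihydroxy-1,2-dihydronaphthalene-2,3-dicarboxylate | COC(=O)C1=Cc2cc(O)c(O)cc2[C@@H](c2cc(C(=O)OCC)oc(=O)c2)[C@@H]1C(=O)OC | intermediate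
16 | (1R,2S)-1-(6-carboxy-2-oxo-2H-pyran-4-yl)-6,7-dihydroxy-1,2-dihydronaphthalene-2,3-dicarboxylic acid | O=C(O)C1=Cc2cc(O)c(O)cc2[C@@H](c2cc(C(=O)O)oc(=O)c2)[C@@H]1C(=O)O | target

**Step count**
Total: 10 steps. Longest linear sequence: 8 steps (1, 2, 3, 6, 7, 8, 9, 10); steps 4 and 5 form the side branch.

**Steps most likely to fail**

Step 6. The pronucleophile may be too weakly acidic to be turned over by the tert-butoxide released in the cycle, or facial selectivity at C1 and C2 may be poor, so that the enantiomeric or diastereomeric purity of 12 is insufficient. The fallback uses stoichiometric, known chemistry and sets out from 10 and 7. Alcohol 10 is treated with PBr3 (Et2O, 0 °C), which brominates with allylic transposition, as is general for Morita–Baylis–Hillman alcohols, to give dimethyl (2Z)-2-(bromomethyl)but-2-enedioate F1. Compound 7 is then alkylated with this bromide using Cs2CO3 in MeCN, an addition–elimination (SN2′) alkylation of an active-methylene compound that forms the same C1–C2 bond without enantiocontrol. The racemate of the required diastereomer is purified on silica and resolved by preparative chromatography on a chiral stationary phase into 12 and its antipode, dimethyl (2R)-2-[(R)-(3,4-dimethoxyphenyl)[6-(ethoxycarbonyl)-2-oxo-2H-pyran-4-yl]methyl]-3-methylidenebutanedioate F2, which is set aside. The route is rejoined at 12.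

Step 8. The ring closure may be diverted by 5-exo carbopalladation, by base- and heat-induced migration of the exocyclic alkene into conjugation with both esters before cyclisation, or by epimerisation at C1 or C2 at 90 °C. The fallback changes the activating group so that closure can run near room temperature. It sets out from 12, which is iodinated with N-iodosuccinimide and catalytic CF3CO2H in MeCN to give dimethyl (2S)-2-[(R)-[6-(ethoxycarbonyl)-2-oxo-2H-pyran-4-yl](2-iodo-4,5-dimethoxyphenyl)methyl]-3-methylidenebutanedioate F3. The aryl iodide should undergo oxidative addition at 25–40 °C under phosphine-free phase-transfer conditions (Pd(OAc)2, n-Bu4NCl, NaHCO3, DMF), where alkene migration and epimerisation are slow. The same 6-endo closure then rejoins the route at 14.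

Step 10. Hydrolysis of the hindered C2 ester may stay incomplete, and long heating in acid may degrade the oxidation-prone catechol or the pyranone. The fallback reverses the order of deprotection and avoids hot mineral acid, setting out from 14. The three esters are cleaved first with Me3SnOH (1,2-dichloroethane, 80 °C, then dilute HCl work-up, which also re-closes any opened lactone) to give (1R,2S)-1-(6-carboxy-2-oxo-2H-pyran-4-yl)-6,7-dimethoxy-1,2-dihydronaphthalene-2,3-dicarboxylic acid F4. BBr3 in CH2Cl2 (−78 → 0 °C, water quench) then removes the two methyl ethers and the route is rejoined at 16.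

**Further compounds**
F1 | step 6 | dimethyl (2Z)-2-(bromomethyl)but-2-enedioate | COC(=O)/C=C(\CBr)C(=O)OC
F2 | step 6 | dimethyl (2R)-2-[(R)-(3,4-dimethoxyphenyl)[6-(ethoxycarbonyl)-2-oxo-2H-pyran-4-yl]methyl]-3-methylidenebutanedioate | COc1ccc([C@H](c2cc(C(=O)OCC)oc(=O)c2)[C@H](C(=C)C(=O)OC)C(=O)OC)cc1OC
F3 | step 8 | dimethyl (2S)-2-[(R)-[6-(ethoxycarbonyl)-2-oxo-2H-pyran-4-yl](2-iodo-4,5-dimethoxyphenyl)methyl]-3-methylidenebutanedioate | Ic1cc(OC)c(OC)cc1[C@@H](c1cc(C(=O)OCC)oc(=O)c1)[C@@H](C(=C)C(=O)OC)C(=O)OC
F4 | step 10 | (1R,2S)-1-(6-carboxy-2-oxo-2H-pyran-4-yl)-6,7-dimethoxy-1,2-dihydronaphthalene-2,3-dicarboxylic acid | O=C(O)C1=Cc2cc(OC)c(OC)cc2[C@@H](c2cc(C(=O)O)oc(=O)c2)[C@@H]1C(=O)O
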